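**Retrosynthetic overview**

1. Feature: each oxolane (ring E: O1, C2 bearing ring B, C3 bearing CH2OH, C4 bearing OH and the ring A benzyl, C5H2; ring F: the same with ring D on C2 and the ring C benzyl on C4) has its C3–C4–C5 unit mapped onto Cβ–Cα–C(=O) of a γ-aryl-α-benzyl butenolide, so the single C2 centre can set C3 and then C4.
2. Endgame: the four O-benzyl groups are removed last; O1–C2 of rings E and F is closed by acid from the octaol obtained by hydride opening of the bis-lactone; both CH2OH groups come from CH2–Si.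
3. Key disconnection: both C3–CH2 bonds and both C4–OH bonds, made together on a bis-butenolide by silylmethyl cuprate addition and oxidation of the resulting enolates.
4. The bis-butenolide comes from an exo-to-endo alkene shift in a bis(benzylidene lactone); its ring B–ring C bond comes from Suzuki coupling of two (S)-γ-aryl-α-benzylidene lactones, each made by Stetter reaction, asymmetric transfer hydrogenation/lactonisation and aldol condensation.
5. Ring order: lactone rings E and F (steps 3 and 7), biaryl bond (step 9), both rings opened (step 14) and reclosed as oxolanes E and F (step 15).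

Key step: step 12

Remark: the biaryl is unsymmetrical (ring B is the C2 aryl of ring E, ring C is the benzyl arm of ring F), so the B–C bond is made by cross-coupling two differently elaborated 5-bromovanillin units; the phenols are carried as benzyl ethers so that no protic acid able to ionise a para-alkoxybenzylic C–O bond is needed before step 15.

**Route**

Step 1
Reactants: 1 5-bromovanillin
Product: 2 4-(benzyloxy)-3-bromo-5-methoxybenzaldehyde
Conditions: BnBr, K2CO3, DMF, 50 °C
Reagents that add atoms: benzyl bromide, BrCc1ccccc1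
Why: Williamson etherification of the phenoxide gives a benzyl ether that should tolerate every base, hydride and organometallic used later and is removable at the end under neutral conditions.

Step 2
Reactants: 2 4-(benzyloxy)-3-bromo-5-methoxybenzaldehyde; 3 methyl acrylate
Product: 4 methyl 4-[4-(benzyloxy)-3-bromo-5-methoxyphenyl]-4-oxobutanoate
Conditions: 3-benzyl-5-(2-hydroxyethyl)-4-methylthiazolium chloride (20 mol %), Et3N, DMF, 70 °C
Reagents that add atoms: none
Why: Stetter reaction, in which the thiazolylidene turns the aldehyde into an acyl-anion equivalent (Breslow intermediate) that adds 1,4 to the acrylate and so delivers the 1,4-keto ester in one C–C bond formation.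

Step 3
Reactants: 4 methyl 4-[4-(benzyloxy)-3-bromo-5-methoxyphenyl]-4-oxobutanoate
Product: 6 (5S)-5-[4-(benzyloxy)-3-bromo-5-methoxyphenyl]oxolan-2-one, via hydroxy ester 5 (not isolated)
Conditions: RuCl(p-cymene)[(S,S)-TsDPEN] (1 mol %), HCO2H–Et3N (5:2), DMF, 40 °C; then PPTS (cat.), toluene, 60 °C
Reagents that add atoms: none
Why: Noyori asymmetric transfer hydrogenation of an aryl alkyl ketone, in which the (S,S)-diamine ruthenium hydride should deliver hydride to the Re face as it does for acetophenone-type ketones to give the (S)-carbinol, which lactonises onto the ester to close ring E with the future C2 centre in place.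

Step 4
Reactants: 6 (5S)-5-[4-(benzyloxy)-3-bromo-5-methoxyphenyl]oxolan-2-one; 7 4-(benzyloxy)-3-methoxybenzaldehyde
Product: 10 (3E,5S)-3-[4-(benzyloxy)-3-methoxybenzylidene]-5-[4-(benzyloxy)-3-bromo-5-methoxyphenyl]oxolan-2-one, via aldol adduct 8 (not isolated), via mesylate 9 (not isolated)
Conditions: LiHMDS, THF, −78 °C; 7; MsCl, −78 → 0 °C; DBU, 0 °C → rt
Reagents that add atoms: none
Why: Aldol condensation (lithium lactone enolate addition to the aldehyde, mesylation of the aldolate, E1cB elimination) should give the conjugated (E)-arylidene lactone without touching the C5–H, which is not acidified in the exocyclic isomer; the alkene geometry is of no consequence because the double bond is moved in step 10.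

Step 5
Reactants: 10 (3E,5S)-3-[4-(benzyloxy)-3-methoxybenzylidene]-5-[4-(benzyloxy)-3-bromo-5-methoxyphenyl]oxolan-2-one
Product: 11 (3E,5S)-3-[4-(benzyloxy)-3-methoxybenzylidene]-5-[4-(benzyloxy)-3-methoxy-5-(4,4,5,5-tetramethyl-1,3,2-dioxaborolan-2-yl)phenyl]oxolan-2-one
Conditions: B2pin2, PdCl2(dppf) (5 mol %), KOAc, 1,4-dioxane, 85 °C
Reagents that add atoms: bis(pinacolato)diboron, CC1(C)OB(OC1(C)C)B1OC(C)(C)C(C)(C)O1
Why: Miyaura borylation of the aryl bromide, with acetate too weak a base to open the lactone or to trigger coupling of the product boronate.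

Step 6
Reactants: 7 4-(benzyloxy)-3-methoxybenzaldehyde; 3 methyl acrylate
Product: 12 methyl 4-[4-(benzyloxy)-3-methoxyphenyl]-4-oxobutanoate
Conditions: 3-benzyl-5-(2-hydroxyethyl)-4-methylthiazolium chloride (20 mol %), Et3N, DMF, 70 °C
Reagents that add atoms: none
Why: Stetter reaction as in step 2, the carbene-derived acyl-anion equivalent of the aldehyde adding 1,4 to methyl acrylate.

Step 7
Reactants: 12 methyl 4-[4-(benzyloxy)-3-methoxyphenyl]-4-oxobutanoate
Product: 14 (5S)-5-[4-(benzyloxy)-3-methoxyphenyl]oxolan-2-one, via hydroxy ester 13 (not isolated)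
Conditions: RuCl(p-cymene)[(S,S)-TsDPEN] (1 mol %), HCO2H–Et3N (5:2), DMF, 40 °C; then PPTS (cat.), toluene, 60 °C
Reagents that add atoms: none
Why: Noyori asymmetric transfer hydrogenation with the same catalyst enantiomer as in step 3 should give the (S)-carbinol by the same facial preference, and lactonisation closes ring F with its C2 centre set.

Step 8
Reactants: 14 (5S)-5-[4-(benzyloxy)-3-methoxyphenyl]oxolan-2-one; 2 4-(benzyloxy)-3-bromo-5-methoxybenzaldehyde
Product: 17 (3E,5S)-3-[4-(benzyloxy)-3-bromo-5-methoxybenzylidene]-5-[4-(benzyloxy)-3-methoxyphenyl]oxolan-2-one, via aldol adduct 15 (not isolated), via mesylate 16 (not isolated)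
Conditions: LiHMDS, THF, −78 °C; 2; MsCl, −78 → 0 °C; DBU, 0 °C → rt
Reagents that add atoms: none
Why: Aldol condensation as in step 4; the silylamide base at −78 °C deprotonates only the lactone α-position and leaves the aryl bromide of the aldehyde partner alone.

Step 9
Reactants: 11 pinacol boronate of the ring A/ring B lactone; 17 (3E,5S)-3-[4-(benzyloxy)-3-bromo-5-methoxybenzylidene]-5-[4-(benzyloxy)-3-methoxyphenyl]oxolan-2-one
Product: 18 biaryl bis(benzylidene lactone) with ring B joined to ring C
Conditions: Pd(OAc)2 (5 mol %), SPhos (10 mol %), K3PO4, toluene/H2O, 60 °C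
Reagents that add atoms: none
Why: Suzuki–Miyaura coupling (oxidative addition of the aryl bromide to zerovalent palladium, transmetalation, reductive elimination), with a biarylphosphine suited to the doubly ortho-oxygenated biaryl; it is run on the exocyclic alkene isomers because their C5–H is not vinylogously acidic and so cannot be epimerised by phosphate.

Step 10
Reactants: 18 biaryl bis(benzylidene lactone)
Product: 19 bis-butenolide with two (5S)-5-aryl-3-benzylfuran-2(5H)-one units
Conditions: RuHCl(CO)(PPh3)3 (10 mol %), toluene, 90 °C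
Reagents that add atoms: none
Why: Metal-hydride alkene isomerisation, in which Ru–H adds to each exocyclic enoate with hydrogen going to the benzylic carbon and the metal to Cα, and β-hydride elimination of a ring C–H then places the double bond in the ring, where the conjugated endocyclic isomer of a five-membered lactone is the more stable; the catalyst is neutral and base-free, so the C5–H that becomes acidic in the product should stay in place.

Step 11
Reactants: 20 (chloromethyl)(isopropoxy)dimethylsilane
Product: 21 [(isopropoxydimethylsilyl)methyl]magnesium chloride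
Conditions: Mg turnings, BrCH2CH2Br (cat.), THF, 40 °C
Reagents that add atoms: magnesium, [Mg]
Why: Grignard formation from the primary chloride gives the hydroxymethyl-anion equivalent, the hindered Si–O-isopropyl group tolerating the organomagnesium.

Step 12
Reactants: 19 bis-butenolide; 21 [(isopropoxydimethylsilyl)methyl]magnesium chloride
Product: 23 bis(α-hydroxy-α-benzyl-β-silylmethyl lactone) with each lactone (3S,4R,5S), via bis(magnesium enolate) 22 (not isolated)
Conditions: 21 (6 equiv), CuBr·SMe2 (3 equiv), THF, −40 °C; 19, −78 → −40 °C; then 2-(phenylsulfonyl)-3-phenyloxaziridine (8 equiv), THF, −78 → −20 °C; aq NH4Cl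
Reagents that add atoms: 2-(phenylsulfonyl)-3-phenyloxaziridine, O=S(=O)(N1OC1c1ccccc1)c1ccccc1
Why: The diorganocuprate complexes each butenolide, adds oxidatively at C3 to a trivalent-copper β-cuprio enolate and reductively eliminates to form the C3–CH2Si bond and the magnesium lactone enolate 22; the enolate carbon C4 then attacks the oxaziridine oxygen, and collapse of the N-sulfonyl hemiaminal releases the sulfonimine and leaves the C4 alkoxide. The closest known reaction type is the trans-selective conjugate addition of cuprates to γ-substituted butenolides combined with hydroxylation of the enolate in the same flask by an N-sulfonyloxaziridine. No ring is closed, since lactone rings E and F are already present and only receive the two new bonds each. C3 is set by the C2 aryl group, which shields one face of the flat butenolide so that the silylmethyl group enters anti to it; C4 is then set by the new C3 substituent, the oxidant approaching the enolate face anti to CH2Si so that OH ends trans and the benzyl group cis to it. The step needs 1,4-addition to outrun removal of the vinylogously acidic C2–H and reductive opening of the benzylic lactone C–O bond, which the weakly basic diorganocuprate at low temperature is chosen to secure, and it needs both units to react alike, which follows because the two butenolides are insulated by the biaryl and each is governed by its own C2 centre.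

Step 13
Reactants: 23 bis(α-hydroxy-α-benzyl-β-silylmethyl lactone)
Product: 24 bis(α-hydroxy-β-hydroxymethyl lactone) with each lactone (3S,4R,5S)
Conditions: KF, KHCO3, 30 % H2O2, THF/MeOH, rt
Reagents that add atoms: hydrogen peroxide, OO
Why: Tamao–Fleming oxidation, in which fluoride-activated alkoxysilicon takes up hydroperoxide and the primary carbon migrates from silicon to oxygen, converts each CH2–Si into CH2–OH without touching a stereocentre.

Step 14
Reactants: 24 bis(α-hydroxy-β-hydroxymethyl lactone)
Product: 25 tetra-O-benzyl octaol with both lactones opened to 1,4-diols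
Conditions: LiAlH4, THF, 0 °C → rt; Rochelle salt work-up
Reagents that add atoms: none
Why: Hydride reduction of each lactone carbonyl to the primary alcohol turns C5 into CH2OH and releases the C2 benzylic alcohol, no bond to a stereocentre being broken.

Step 15
Reactants: 25 tetra-O-benzyl octaol
Product: 26 tetra-O-benzyl ether of the target with both oxolanes (2S,3R,4S)
Conditions: CSA (0.2 equiv), CH2Cl2/MeCN, 0 °C
Reagents that add atoms: none
Why: Acid-catalysed cycloetherification through the para-benzyloxybenzylic cation at C2, which only the C5 hydroxyl can trap in a five-membered ring (the C3-CH2OH and C4-OH would give oxetanes); attack anti to the C3 hydroxymethyl, reinforced by reversibility, should give the 2,3-trans oxolane, and the mild acid at low temperature is meant to keep the kinetic O-closure ahead of Friedel–Crafts capture by ring A or ring C.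

Step 16
Reactants: 26 tetra-O-benzyl ether of the target
Product: 27 CNP0269573.1
Conditions: H2 (1 atm), Pd/C (10 %), EtOAc/MeOH, rt
Reagents that add atoms: none
Why: Catalytic hydrogenolysis cleaves the four aryl benzyl ethers, which react much faster than the ring benzylic C2–O bonds, so the free tetraphenol should form under neutral conditions that cannot trigger the acid-induced aryltetralin rearrangement of this lignan type.

**Compound list**

1 | 5-bromovanillin (3-bromo-4-hydroxy-5-methoxybenzaldehyde) | COc1cc(C=O)cc(Br)c1O | starting material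
2 | 4-(benzyloxy)-3-bromo-5-methoxybenzaldehyde | COc1cc(C=O)cc(Br)c1OCc1ccccc1 | intermediate
3 | methyl acrylate | C=CC(=O)OC | starting material
4 | methyl 4-[4-(benzyloxy)-3-bromo-5-methoxyphenyl]-4-oxobutanoate | COC(=O)CCC(=O)c1cc(OC)c(OCc2ccccc2)c(Br)c1 | intermediate
5 | methyl (4S)-4-[4-(benzyloxy)-3-bromo-5-methoxyphenyl]-4-hydroxybutanoate | COC(=O)CC[C@H](O)c1cc(OC)c(OCc2ccccc2)c(Br)c1 | intermediate
6 | (5S)-5-[4-(benzyloxy)-3-bromo-5-methoxyphenyl]oxolan-2-one | O=C1CC[C@@H](c2cc(OC)c(OCc3ccccc3)c(Br)c2)O1 | intermediate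
7 | 4-(benzyloxy)-3-methoxybenzaldehyde (O-benzylvanillin) | COc1cc(C=O)ccc1OCc1ccccc1 | starting material
8 | (5S)-3-{[4-(benzyloxy)-3-methoxyphenyl](hydroxy)methyl}-5-[4-(benzyloxy)-3-bromo-5-methoxyphenyl]oxolan-2-one, lithium alkoxide in the flask, mixture at C3 and the carbinol carbon | COc1cc(C(O)C2C[C@@H](c3cc(OC)c(OCc4ccccc4)c(Br)c3)OC2=O)ccc1OCc1ccccc1 | intermediate
9 | methanesulfonate of 8 | COc1cc(C(OS(C)(=O)=O)C2C[C@@H](c3cc(OC)c(OCc4ccccc4)c(Br)c3)OC2=O)ccc1OCc1ccccc1 | intermediate
10 | (3E,5S)-3-[4-(benzyloxy)-3-methoxybenzylidene]-5-[4-(benzyloxy)-3-bromo-5-methoxyphenyl]oxolan-2-one | COc1cc(/C=C2\C[C@@H](c3cc(OC)c(OCc4ccccc4)c(Br)c3)OC2=O)ccc1OCc1ccccc1 | intermediate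
11 | (3E,5S)-3-[4-(benzyloxy)-3-methoxybenzylidene]-5-[4-(benzyloxy)-3-methoxy-5-(4,4,5,5-tetramethyl-1,3,2-dioxaborolan-2-yl)phenyl]oxolan-2-one | COc1cc(/C=C2\C[C@@H](c3cc(OC)c(OCc4ccccc4)c(B4OC(C)(C)C(C)(C)O4)c3)OC2=O)ccc1OCc1ccccc1 | intermediate
12 | methyl 4-[4-(benzyloxy)-3-methoxyphenyl]-4-oxobutanoate | COC(=O)CCC(=O)c1ccc(OCc2ccccc2)c(OC)c1 | intermediate
13 | methyl (4S)-4-[4-(benzyloxy)-3-methoxyphenyl]-4-hydroxybutanoate | COC(=O)CC[C@H](O)c1ccc(OCc2ccccc2)c(OC)c1 | intermediate
14 | (5S)-5-[4-(benzyloxy)-3-methoxyphenyl]oxolan-2-one | O=C1CC[C@@H](c2ccc(OCc3ccccc3)c(OC)c2)O1 | intermediate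
15 | (5S)-3-{[4-(benzyloxy)-3-bromo-5-methoxyphenyl](hydroxy)methyl}-5-[4-(benzyloxy)-3-methoxyphenyl]oxolan-2-one, lithium alkoxide in the flask, mixture at C3 and the carbinol carbon | COc1cc(C(O)C2C[C@@H](c3ccc(OCc4ccccc4)c(OC)c3)OC2=O)cc(Br)c1OCc1ccccc1 | intermediate
16 | methanesulfonate of 15 | COc1cc(C(OS(C)(=O)=O)C2C[C@@H](c3ccc(OCc4ccccc4)c(OC)c3)OC2=O)cc(Br)c1OCc1ccccc1 | intermediate
17 | (3E,5S)-3-[4-(benzyloxy)-3-bromo-5-methoxybenzylidene]-5-[4-(benzyloxy)-3-methoxyphenyl]oxolan-2-one | COc1cc(/C=C2\C[C@@H](c3ccc(OCc4ccccc4)c(OC)c3)OC2=O)cc(Br)c1OCc1ccccc1 | intermediate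
18 | biaryl bis(benzylidene lactone): ring B (C5 aryl of the (3E,5S)-lactone carrying the ring A benzylidene) bonded to ring C (benzylidene aryl of the (3E,5S)-lactone carrying ring D at C5), all four phenols as benzyl ethers | COc1cc(/C=C2\C[C@@H](c3cc(OC)c(OCc4ccccc4)c(-c4cc(/C=C5\C[C@@H](c6ccc(OCc7ccccc7)c(OC)c6)OC5=O)cc(OC)c4OCc4ccccc4)c3)OC2=O)ccc1OCc1ccccc1 | intermediate
19 | bis-butenolide: (5S)-5-(ring B)-3-(ring A methyl)furan-2(5H)-one and (5S)-5-(ring D)-3-(ring C methyl)furan-2(5H)-one on the B–C biaryl, all four phenols as benzyl ethers | COc1cc(CC2=C[C@@H](c3cc(OC)c(OCc4ccccc4)c(-c4cc(CC5=C[C@@H](c6ccc(OCc7ccccc7)c(OC)c6)OC5=O)cc(OC)c4OCc4ccccc4)c3)OC2=O)ccc1OCc1ccccc1 | intermediate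
20 | (chloromethyl)(isopropoxy)dimethylsilane | ClC[Si](C)(C)OC(C)C | starting material
21 | [(isopropoxydimethylsilyl)methyl]magnesium chloride | CC(C)O[Si](C)(C)C[Mg]Cl | intermediate
22 | bis(chloromagnesium lactone enolate) with CH2Si at C3 trans to the C2 aryl in both rings | COc1cc(CC2=C(O[Mg]Cl)O[C@H](c3cc(OC)c(OCc4ccccc4)c(-c4cc(CC5=C(O[Mg]Cl)O[C@H](c6ccc(OCc7ccccc7)c(OC)c6)[C@H]5C[Si](C)(C)OC(C)C)cc(OC)c4OCc4ccccc4)c3)[C@H]2C[Si](C)(C)OC(C)C)ccc1OCc1ccccc1 | intermediate
23 | bis[(3S,4R,5S)-5-aryl-3-benzyl-3-hydroxy-4-{[isopropoxy(dimethyl)silyl]methyl}oxolan-2-one] on the B–C biaryl (aryl trans to CH2Si, OH trans to CH2Si, benzyl cis to CH2Si) | COc1cc(C[C@@]2(O)C(=O)O[C@H](c3cc(OC)c(OCc4ccccc4)c(-c4cc(C[C@@]5(O)C(=O)O[C@H](c6ccc(OCc7ccccc7)c(OC)c6)[C@H]5C[Si](C)(C)OC(C)C)cc(OC)c4OCc4ccccc4)c3)[C@H]2C[Si](C)(C)OC(C)C)ccc1OCc1ccccc1 | intermediate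
24 | bis[(3S,4R,5S)-5-aryl-3-benzyl-3-hydroxy-4-(hydroxymethyl)oxolan-2-one] on the B–C biaryl | COc1cc(C[C@@]2(O)C(=O)O[C@H](c3cc(OC)c(OCc4ccccc4)c(-c4cc(C[C@@]5(O)C(=O)O[C@H](c6ccc(OCc7ccccc7)c(OC)c6)[C@H]5CO)cc(OC)c4OCc4ccccc4)c3)[C@H]2CO)ccc1OCc1ccccc1 | intermediate
25 | tetra-O-benzyl octaol: each unit ArCH(OH)–CH(CH2OH)–C(OH)(CH2Ar')–CH2OH with the three stereocentres as in 24 | COc1cc(C[C@@](O)(CO)[C@H](CO)[C@H](O)c2cc(OC)c(OCc3ccccc3)c(-c3cc(C[C@@](O)(CO)[C@H](CO)[C@H](O)c4ccc(OCc5ccccc5)c(OC)c4)cc(OC)c3OCc3ccccc3)c2)ccc1OCc1ccccc1 | intermediate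
26 | tetra-O-benzyl ether of the target, both oxolanes (2S,3R,4S) in the O1/C2-aryl numbering | COc1cc(C[C@@]2(O)CO[C@H](c3cc(OC)c(OCc4ccccc4)c(-c4cc(C[C@@]5(O)CO[C@H](c6ccc(OCc7ccccc7)c(OC)c6)[C@H]5CO)cc(OC)c4OCc4ccccc4)c3)[C@H]2CO)ccc1OCc1ccccc1 | intermediate
27 | CNP0269573.1, both oxolanes (2S,3R,4S) | COc1cc(C[C@@]2(O)CO[C@H](c3cc(OC)c(O)c(-c4cc(C[C@@]5(O)CO[C@H](c6ccc(O)c(OC)c6)[C@H]5CO)cc(OC)c4O)c3)[C@H]2CO)ccc1O | target

**Step count and risks**

Total step count: 16. Longest linear sequence: 12 steps (steps 1, 2, 3, 4, 5, 9, 10, 12, 13, 14, 15, 16).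

Steps most likely to fail:

Step 12. The organometallic may remove the acidic C2–H of the butenolides or open the benzylic lactone C–O bond by electron transfer instead of adding. Oxygen transfer to the magnesium/copper enolates may also be slow, with the oxidant consumed by residual organocopper or the enolate adding to the sulfonimine. Fallback: starting from 19, the same cuprate is added in the presence of Me3SiCl (THF, −78 °C), which speeds the 1,4-addition relative to proton transfer and traps both enolates as they form, to give after non-aqueous work-up the bis(trimethylsilyl ketene acetal) F1. Rubottom oxidation of F1 with dimethyldioxirane (acetone/CH2Cl2, −78 °C) on the face anti to the C3 substituent, followed by brief aqueous citric acid to remove the silyl groups, returns to the route at 23.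

Step 10. The double bonds may migrate incompletely if the electron-rich arylidene isomer is not sufficiently disfavoured, or the C2 configuration may erode through further hydride chain-walking. Fallback: starting from 18, conjugate reduction (NaBH4, NiCl2·6H2O, MeOH/THF, 0 °C) gives the bis(α-benzyl lactone) F2. Enolisation and selenenylation (LiHMDS, THF, −78 °C; PhSeBr) give the bis(α-benzyl-α-phenylselanyl lactone) F3. Oxidation (H2O2, pyridine, CH2Cl2, 0 °C) and selenoxide syn-elimination toward the ring C–H then return to the route at 19 without any base or metal hydride touching C2; material that eliminates toward the benzylic carbon is 18 and is recycled.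

Step 15. The C2 benzylic cation may be captured by the electron-rich benzyl ring on C4 to give an aryltetralin, or the closure may give mixtures at C2 if it does not equilibrate cleanly. Fallback: starting from 24, partial reduction (DIBAL-H, CH2Cl2/THF, −78 °C) gives the bis-lactol F4, and ionic reduction of the lactol carbons (Et3SiH, BF3·OEt2, CH2Cl2, −78 °C) returns to the route at 26. The O1–C2 bond is never broken in this sequence, so the C2 configuration set in steps 3 and 7 is carried through and steps 14 and 15 are bypassed.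

**Further compounds**

F1 | step 12 | bis(trimethylsilyl ketene acetal) of the bis(α-benzyl-β-silylmethyl lactone), CH2Si trans to the C2 aryl in both rings | COc1cc(CC2=C(O[Si](C)(C)C)O[C@H](c3cc(OC)c(OCc4ccccc4)c(-c4cc(CC5=C(O[Si](C)(C)C)O[C@H](c6ccc(OCc7ccccc7)c(OC)c6)[C@H]5C[Si](C)(C)OC(C)C)cc(OC)c4OCc4ccccc4)c3)[C@H]2C[Si](C)(C)OC(C)C)ccc1OCc1ccccc1
F2 | step 10 | bis(α-benzyl lactone) from conjugate reduction of 18, (5S) in both rings, mixture at C3 | COc1cc(CC2C[C@@H](c3cc(OC)c(OCc4ccccc4)c(-c4cc(CC5C[C@@H](c6ccc(OCc7ccccc7)c(OC)c6)OC5=O)cc(OC)c4OCc4ccccc4)c3)OC2=O)ccc1OCc1ccccc1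
F3 | step 10 | bis(α-benzyl-α-phenylselanyl lactone), (5S) in both rings, mixture at C3 | COc1cc(CC2([Se]c8ccccc8)C[C@@H](c3cc(OC)c(OCc4ccccc4)c(-c4cc(CC5([Se]c9ccccc9)C[C@@H](c6ccc(OCc7ccccc7)c(OC)c6)OC5=O)cc(OC)c4OCc4ccccc4)c3)OC2=O)ccc1OCc1ccccc1
F4 | step 15 | bis-lactol from partial reduction of 24, lactol carbons as anomer mixtures | COc1cc(C[C@@]2(O)C(O)O[C@H](c3cc(OC)c(OCc4ccccc4)c(-c4cc(C[C@@]5(O)C(O)O[C@H](c6ccc(OCc7ccccc7)c(OC)c6)[C@H]5CO)cc(OC)c4OCc4ccccc4)c3)[C@H]2CO)ccc1OCc1ccccc1
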